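**Plan**

- Retrosynthesis: the acetate pattern goes last (C7 acetate and free C6 hydroxyl from the cyclic orthoacetate of a cis-diol; C4 and C10 acetates from benzyl ethers). The nortricyclane is then cut at the cyclopropane bond C1–C3 and at the bond C9–C2 between the bridging CH2 and the cyclopropane CH, leaving a cis-decalin C1 tosylhydrazone with C9 as a CH2I group on C4a. The C4a–C9 bond is cut next ([2,3] shift from a 3α-oxygen), and the decalin goes back to a 2-substituted cyclohexane-1,3-dione and methyl vinyl ketone.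
- Forward order: ring A is annulated onto the dione ring (ring B); gem-dimethyl, cis-diol, C3 methyl, C9 and the C4 oxygen are placed on the decalin; one flask then closes the five-membered ring C4a–C9–C2–C1–C8a and after it the three-membered ring C1–C2–C3.
- Feature used: the cyclopropane carbon C2 that holds the bridge C9 is bonded to C1, which in a decalin can be a hydrazone carbon whose only acidic neighbour is C2 (C8a is quaternary). C9 hangs on C4a, opposite C2 across ring B, as a neopentyl carbon without β-hydrogen. Once bridged, the C3–H bond lies endo and 1,3 to C1.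
- Stereochemistry: C8a comes from the enantioselective aldol condensation. C6, C7, C4a, C4 and C3 are relayed from it (axial hydride delivery, suprafacial [2,3] shift, hydroxyl-directed epoxidation, anti epoxide opening). C1, C2 and C3 of the cage are fixed by the geometry of the bridging.

Key step: step 20

Remark: all bicyclic intermediates and the cage carry naphthalene locants (C1 to C8, C4a, C8a; C9 is the carbon on C4a, C10 the carbon on C8a), α is the face of ring B that carries C10, TBS is tert-butyldimethylsilyl, and 1, 2 and 5 are assumed to be bought.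

Step 1
Reactants: 1 1,5-dimethoxycyclohexa-1,4-diene; 2 benzyl chloromethyl ether
Product: 4 2-[(benzyloxy)methyl]cyclohexane-1,3-dione, via alkylated bis(enol ether) 3 (not isolated)
Conditions: t-BuLi, HMPA, THF, −78 °C; 2; then 1 M HCl, acetone, 23 °C
Reagents that add atoms: water O
Why: Deprotonation of the C6 methylene between the two enol-ether carbons, C-alkylation of the cyclohexadienyl anion by the chloromethyl ether and acid hydrolysis of both enol ethers should give the 2-substituted 1,3-dione (alkylation of a Birch-type bis(enol ether) anion, no stereocentre).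

Step 2
Reactants: 4 2-[(benzyloxy)methyl]cyclohexane-1,3-dione; 5 methyl vinyl ketone
Product: 7 (8aS)-8a-[(benzyloxy)methyl]-3,4,8,8a-tetrahydronaphthalene-1,6(2H,7H)-dione, via triketone 6 (not isolated)
Conditions: Et3N (cat.), neat, 23 °C; then N-tosyl-(Sa)-binam-L-prolinamide (5 mol %), PhCO2H (cat.), neat, 23 °C
Reagents that add atoms: none
Why: Michael addition and enamine-catalysed intramolecular aldol condensation (Hajos–Parrish–Eder–Sauer–Wiechert form of the Robinson annulation) should close ring A, the L-proline-derived amide choosing between the two enantiotopic ring carbonyls and so setting C8a as (S).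

Step 3
Reactants: 7 enedione
Product: 8 (8aS)-8a-[(benzyloxy)methyl]-1α-hydroxy-1,2,3,4,8,8a-hexahydronaphthalen-6(7H)-one
Conditions: NaBH4 (0.3 equiv), EtOH, −20 °C
Reagents that add atoms: none
Why: The saturated C1 ketone is more electrophilic than the enone carbonyl and takes hydride axially from the β-face, as in the parent Wieland–Miescher ketone, to give the equatorial 1α-alcohol (chemoselective borohydride reduction).

Step 4
Reactants: 8 hydroxy enone
Product: 9 1α-O-TBS ether of 8
Conditions: TBSCl, imidazole, DMF, 23 °C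
Reagents that add atoms: tert-butyldimethylsilyl chloride CC(C)(C)[Si](C)(C)Cl
Why: Silylation of the secondary alcohol masks C1 for the basic steps that follow (silyl ether protection, no stereocentre touched).

Step 5
Reactants: 9 silyloxy enone
Product: 10 5,5-dimethyl-6-ketone with the alkene moved to C4=C4a
Conditions: KOtBu, MeI (excess), t-BuOH, 23 °C
Reagents that add atoms: iodomethane CI
Why: The extended enolate is alkylated twice at C5 and the alkene ends at C4=C4a (deconjugative gem-dimethylation of a bicyclic enone).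

Step 6
Reactants: 10 β,γ-unsaturated ketone
Product: 11 diosphenol (6-oxo-7-hydroxy-C7=C8 enol)
Conditions: O2 (1 atm), KOtBu, t-BuOH/DME, 23 °C
Reagents that add atoms: dioxygen O=O
Why: Base-mediated autoxidation at C7, the only enolisable position next to the C6 ketone, should give the enolised α-diketone (diosphenol formation).

Step 7
Reactants: 11 diosphenol
Product: 12 6α,7α-diol
Conditions: NaBH4, EtOH, 0 °C
Reagents that add atoms: none
Why: Borohydride reduces the diosphenol through its α-hydroxy ketone tautomer; C6 takes hydride axially to give the equatorial 6α-alcohol and C7 takes hydride from the β-face because its α-face is screened by the syn-axial C10 and 5α-methyl groups, so the cis-diol should result.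

Step 8
Reactants: 12 cis-diol
Product: 13 6α,7α-O-isopropylidene acetal of 12
Conditions: Me2C(OMe)2, PPTS (cat.), acetone, 23 °C
Reagents that add atoms: 2,2-dimethoxypropane COC(C)(C)OC
Why: Acid-catalysed transacetalisation of a cis-1,2-diol (isopropylidene acetal formation).

Step 9
Reactants: 13 acetonide
Product: 14 3-oxo derivative of 13 (C3 ketone conjugated to C4=C4a)
Conditions: Rh2(cap)4 (dirhodium tetrakis(caprolactamate), 1 mol %), t-BuOOH, K2CO3, CH2Cl2, 23 °C
Reagents that add atoms: tert-butyl hydroperoxide CC(C)(C)OO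
Why: Catalytic allylic oxidation attacks C3, the only allylic methylene of the C4=C4a alkene (the other allylic carbons are quaternary), and gives the conjugated enone.

Step 10
Reactants: 14 enone
Product: 15 3α-hydroxy-3β-methyl tertiary allylic alcohol
Conditions: MeLi, THF, −78 °C
Reagents that add atoms: methyllithium [Li]C
Why: 1,2-Addition to the enone carbonyl along the axial trajectory on the β-face, where only the axial C1–H is met, should place the methyl group β and the oxygen α (carbonyl addition of an organolithium).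

Step 11
Reactants: 15 tertiary allylic alcohol
Product: 16 3α-O-[(tributylstannyl)methyl] ether of 15
Conditions: KH, Bu3SnCH2I, 18-crown-6 (cat.), THF, 0 to 23 °C
Reagents that add atoms: (iodomethyl)tributylstannane CCCC[Sn](CCCC)(CCCC)CI
Why: Williamson etherification of the potassium alkoxide with the activated iodomethylstannane gives the precursor for the Wittig–Still rearrangement.

Step 12
Reactants: 16 stannylmethyl ether
Product: 18 homoallylic alcohol with C9H2OH on the α-face of C4a and a C3=C4 alkene that bears the C3 methyl group, via lithiomethyl ether 17 (not isolated)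
Conditions: n-BuLi, THF, −78 to 0 °C
Reagents that add atoms: none
Why: Tin–lithium exchange gives the α-alkoxymethyllithium, which undergoes the [2,3]-Wittig–Still rearrangement suprafacially, so the 3α-oxygen delivers the CH2O unit to the α-face of C4a and sets this quaternary centre cis to C10.

Step 13
Reactants: 18 homoallylic alcohol
Product: 19 3α,4α-epoxide of 18
Conditions: VO(acac)2 (cat.), t-BuOOH, CH2Cl2, 0 to 23 °C
Reagents that add atoms: tert-butyl hydroperoxide CC(C)(C)OO
Why: Vanadium-catalysed epoxidation directed by the homoallylic C9 hydroxyl delivers oxygen to the alkene face syn to C9, the α-face (hydroxyl-directed epoxidation).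

Step 14
Reactants: 19 epoxy alcohol
Product: 20 diol with 4α-hydroxyl, 3α-methyl (3β-H) and free C9 hydroxyl
Conditions: BH3·THF, LiBH4 (cat.), THF, 0 to 23 °C; aq. NaOH work-up
Reagents that add atoms: none
Why: Borane-activated, borohydride-catalysed reductive opening of the trisubstituted epoxide puts hydride on the more substituted carbon C3 with inversion and keeps the 4α-oxygen, which gives 3β-H and 3α-methyl (anti-Markovnikov epoxide reduction).

Step 15
Reactants: 20 diol
Product: 21 C9 iodide (4a-CH2I) with free 4α-hydroxyl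
Conditions: I2, PPh3, imidazole, toluene, 80 °C
Reagents that add atoms: iodine II
Why: Appel-type iodination through the alkoxyphosphonium salt should take the primary C9 alcohol in preference to the more hindered secondary 4α-alcohol.

Step 16
Reactants: 21 iodo alcohol
Product: 22 4α-O-benzyl ether of 21
Conditions: 2-benzyloxy-1-methylpyridinium triflate, MgO, PhCF3, 85 °C
Reagents that add atoms: 2-benzyloxy-1-methylpyridinium triflate C[n+]1ccccc1OCc1ccccc1.[O-]S(=O)(=O)C(F)(F)F
Why: Benzyl transfer from the pyridinium salt under neutral conditions etherifies the hindered alcohol without forming an alkoxide next to the γ-iodide (benzyl ether protection).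

Step 17
Reactants: 22 benzyl ether
Product: 23 1α-alcohol (silyl group removed)
Conditions: HF·pyridine, THF/pyridine, 23 °C
Reagents that add atoms: none
Why: Fluoride cleavage of the silyl ether under buffered acidic conditions frees the C1 alcohol without an alkoxide that could displace the C9 iodide (desilylation).

Step 18
Reactants: 23 alcohol
Product: 24 C1 ketone
Conditions: Dess–Martin periodinane, NaHCO3, CH2Cl2, 23 °C
Reagents that add atoms: none
Why: Buffered hypervalent-iodine oxidation of the secondary alcohol gives the ketone without touching the acetal or the iodide (Dess–Martin oxidation).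

Step 19
Reactants: 24 ketone
Product: 25 (E)-N-tosylhydrazone of 24
Conditions: TsNHNH2, EtOH, 60 °C
Reagents that add atoms: p-toluenesulfonyl hydrazide Cc1ccc(cc1)S(=O)(=O)NN
Why: Condensation of the ketone with the sulfonyl hydrazide should give the hydrazone with the sulfonamide nitrogen anti to the quaternary C8a (tosylhydrazone formation).

Step 20
Reactants: 25 tosylhydrazone
Product: 30 nortricyclane with cyclopropane C1–C2–C3 and bridge C9 that keeps the 4α- and 10-O-benzyl groups and the 6α,7α-acetonide, via dianion 26 (not isolated), via bridged lithium tosylhydrazonate 27 (not isolated), via diazoalkane 28 (not isolated), via carbene 29 (not isolated)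
Conditions: LDA (2.2 equiv), THF/DMPU, −78 to −20 °C; then diglyme, 150 °C
Reagents that add atoms: none
Why: Proposed new method: LDA removes N–H and then the syn α-proton at C2 (the only enolisable position, since C8a is quaternary) to give dianion 26, whose C2 carbanion displaces the neopentyl iodide of C9 across ring B in a boat (5-exo-tet with respect to the ring C4a–C9–C2–C3–C4, closing the bicyclo[2.2.1]heptane of 27), and on heating 27 loses lithium p-toluenesulfinate to give diazoalkane 28 and then carbene 29, which inserts into the endo C3–H bond (1,3 C–H insertion, closing the three-membered ring). The closest known reaction types are the C-alkylation of tosylhydrazone dianions by primary iodides and the aprotic Bamford–Stevens reaction of camphor tosylhydrazone, which gives tricyclene by the same 1,3-insertion; the transannular displacement at a neopentyl carbon and the union of both events in one flask are new. C2 can only be bridged on the α-face because C4a holds C9 there, C1 gets its hydrogen from C3 and its new bond on the endo face, and C3 reacts with retention, so the three new stereocentres are dictated by the cage. The step needs C- over N-alkylation, ring closure before Shapiro-type loss of sulfinate from the dianion, and insertion over 1,2-shift: the (E)-hydrazone keeps the sulfonamide nitrogen away from C9, the iodide has no β-hydrogen, the low temperature holds the dianion, and the carbene has no β-hydrogen that can migrate (C2 is a bridgehead, C8a is quaternary) while the tertiary endo C3–H bond lies within bonding distance.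

Step 21
Reactants: 30 dibenzyl ether
Product: 31 4α,10-diol
Conditions: H2 (1 atm), Pd(OH)2/C, EtOAc, 23 °C
Reagents that add atoms: none
Why: Hydrogenolysis of both benzyl ethers on Pd(OH)2 should leave the cyclopropane of the nortricyclane intact under these mild conditions (debenzylation).

Step 22
Reactants: 31 diol
Product: 32 4α,10-diacetate
Conditions: Ac2O, DMAP, pyridine, 40 °C
Reagents that add atoms: acetic anhydride CC(=O)OC(C)=O
Why: Nucleophile-catalysed acylation esterifies the primary and the hindered cyclopropylcarbinyl alcohol with retention at C4 (acetylation).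

Step 23
Reactants: 32 diacetate acetonide
Product: 33 6α,7α-diol 4α,10-diacetate
Conditions: AcOH/H2O (4:1), 45 °C
Reagents that add atoms: none
Why: Mild acid hydrolysis removes the isopropylidene acetal under conditions too weak to ionise the cyclopropylcarbinyl acetate (acetal cleavage).

Step 24
Reactants: 33 diol diacetate
Product: 35 target CNP0197219.1, via cyclic orthoacetate 34 (not isolated)
Conditions: MeC(OMe)3, CSA (cat.), CH2Cl2, 23 °C; then AcOH/H2O, 23 °C
Reagents that add atoms: trimethyl orthoacetate COC(C)(OC)OC; water O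
Why: Orthoester exchange gives cyclic orthoacetate 34, and its mild hydrolysis should open with the usual preference for the ester on the axial oxygen and the free hydroxyl on the equatorial one, here the C7 acetate and the C6 hydroxyl, as ring A in the cage holds the C7 oxygen axial (regioselective orthoester monoacylation of a cis-diol).

**Compound list**

1 | 1,5-dimethoxycyclohexa-1,4-diene | COC1=CCC=C(OC)C1 | starting material
2 | benzyl chloromethyl ether | ClCOCc1ccccc1 | starting material
3 | 6-[(benzyloxy)methyl]-1,5-dimethoxycyclohexa-1,4-diene (alkylated bis(enol ether)) | COC1=CCC=C(OC)C1COCc1ccccc1 | intermediate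
4 | 2-[(benzyloxy)methyl]cyclohexane-1,3-dione | O=C1CCCC(=O)C1COCc1ccccc1 | intermediate
5 | methyl vinyl ketone (but-3-en-2-one) | CC(=O)C=C | starting material
6 | 2-[(benzyloxy)methyl]-2-(3-oxobutyl)cyclohexane-1,3-dione (triketone) | CC(=O)CCC1(COCc2ccccc2)C(=O)CCCC1=O | intermediate
7 | (8aS)-8a-[(benzyloxy)methyl]-3,4,8,8a-tetrahydronaphthalene-1,6(2H,7H)-dione | O(Cc1ccccc1)C[C@]12CCC(=O)C=C1CCCC2=O | intermediate
8 | (8aS)-8a-[(benzyloxy)methyl]-1α-hydroxy-1,2,3,4,8,8a-hexahydronaphthalen-6(7H)-one | O(Cc1ccccc1)C[C@]12CCC(=O)C=C1CCC[C@@H]2O | intermediate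
9 | 1α-O-TBS ether of 8 | O(Cc1ccccc1)C[C@]12CCC(=O)C=C1CCC[C@@H]2O[Si](C)(C)C(C)(C)C | intermediate
10 | 8a-[(benzyloxy)methyl]-1α-(TBS-oxy)-5,5-dimethyl-1,2,3,5,8,8a-hexahydronaphthalen-6(7H)-one (C4=C4a alkene) | O(Cc1ccccc1)C[C@]12CCC(=O)C(C)(C)C1=CCC[C@@H]2O[Si](C)(C)C(C)(C)C | intermediate
11 | diosphenol of 10 (6-oxo; 7-hydroxy; C7=C8 and C4=C4a alkenes) | O(Cc1ccccc1)C[C@]12C=C(O)C(=O)C(C)(C)C1=CCC[C@@H]2O[Si](C)(C)C(C)(C)C | intermediate
12 | 6α,7α-diol (8a-CH2OBn; 1α-OTBS; 5,5-dimethyl; C4=C4a alkene) | O(Cc1ccccc1)C[C@]12C[C@H](O)[C@H](O)C(C)(C)C1=CCC[C@@H]2O[Si](C)(C)C(C)(C)C | intermediate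
13 | 6α,7α-O-isopropylidene acetal of 12 | O(Cc1ccccc1)C[C@]12C[C@@H]3OC(C)(C)O[C@@H]3C(C)(C)C1=CCC[C@@H]2O[Si](C)(C)C(C)(C)C | intermediate
14 | 3-oxo derivative of 13 (C3 ketone conjugated to C4=C4a) | O(Cc1ccccc1)C[C@]12C[C@@H]3OC(C)(C)O[C@@H]3C(C)(C)C1=CC(=O)C[C@@H]2O[Si](C)(C)C(C)(C)C | intermediate
15 | 3α-hydroxy-3β-methyl tertiary allylic alcohol from 14 | O(Cc1ccccc1)C[C@]12C[C@@H]3OC(C)(C)O[C@@H]3C(C)(C)C1=C[C@](C)(O)C[C@@H]2O[Si](C)(C)C(C)(C)C | intermediate
16 | 3α-O-[(tributylstannyl)methyl] ether of 15 | O(Cc1ccccc1)C[C@]12C[C@@H]3OC(C)(C)O[C@@H]3C(C)(C)C1=C[C@](C)(OC[Sn](CCCC)(CCCC)CCCC)C[C@@H]2O[Si](C)(C)C(C)(C)C | intermediate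
17 | 3α-O-(lithiomethyl) ether | O(Cc1ccccc1)C[C@]12C[C@@H]3OC(C)(C)O[C@@H]3C(C)(C)C1=C[C@](C)(OC[Li])C[C@@H]2O[Si](C)(C)C(C)(C)C | intermediate
18 | homoallylic alcohol (4a-CH2OH on the α-face, cis to C10; 3-methyl; C3=C4 alkene) | O(Cc1ccccc1)C[C@]12C[C@@H]3OC(C)(C)O[C@@H]3C(C)(C)[C@@]1(CO)C=C(C)C[C@@H]2O[Si](C)(C)C(C)(C)C | intermediate
19 | 3α,4α-epoxide of 18 | O(Cc1ccccc1)C[C@]12C[C@@H]3OC(C)(C)O[C@@H]3C(C)(C)[C@@]1(CO)[C@@H]4O[C@]4(C)C[C@@H]2O[Si](C)(C)C(C)(C)C | intermediate
20 | diol (4α-OH; 3α-methyl and 3β-H; 4a-CH2OH) | O(Cc1ccccc1)C[C@]12C[C@@H]3OC(C)(C)O[C@@H]3C(C)(C)[C@@]1(CO)[C@H](O)[C@H](C)C[C@@H]2O[Si](C)(C)C(C)(C)C | intermediate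
21 | C9 iodide (4a-CH2I) with free 4α-hydroxyl | O(Cc1ccccc1)C[C@]12C[C@@H]3OC(C)(C)O[C@@H]3C(C)(C)[C@@]1(CI)[C@H](O)[C@H](C)C[C@@H]2O[Si](C)(C)C(C)(C)C | intermediate
22 | 4α-O-benzyl ether of 21 | O(Cc1ccccc1)C[C@]12C[C@@H]3OC(C)(C)O[C@@H]3C(C)(C)[C@@]1(CI)[C@H](OCc1ccccc1)[C@H](C)C[C@@H]2O[Si](C)(C)C(C)(C)C | intermediate
23 | 1α-alcohol (22 without the silyl group) | O(Cc1ccccc1)C[C@]12C[C@@H]3OC(C)(C)O[C@@H]3C(C)(C)[C@@]1(CI)[C@H](OCc1ccccc1)[C@H](C)C[C@@H]2O | intermediate
24 | C1 ketone | O(Cc1ccccc1)C[C@]12C[C@@H]3OC(C)(C)O[C@@H]3C(C)(C)[C@@]1(CI)[C@H](OCc1ccccc1)[C@H](C)CC2=O | intermediate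
25 | (E)-N-tosylhydrazone of 24 | O(Cc1ccccc1)C[C@]12C[C@@H]3OC(C)(C)O[C@@H]3C(C)(C)[C@@]1(CI)[C@H](OCc1ccccc1)[C@H](C)C/C2=N\NS(=O)(=O)c1ccc(C)cc1 | intermediate
26 | dilithium dianion of 25 (deprotonated at N and at C2) | O(Cc1ccccc1)C[C@]12C[C@@H]3OC(C)(C)O[C@@H]3C(C)(C)[C@@]1(CI)[C@H](OCc1ccccc1)[C@H](C)[CH-]/C2=N\[N-]S(=O)(=O)c1ccc(C)cc1.[Li+].[Li+] | intermediate
27 | lithium salt of the bridged tosylhydrazone (C9–C2 bond closed; bicyclo[2.2.1]heptane) | O(Cc1ccccc1)C[C@]12C[C@@H]3OC(C)(C)O[C@@H]3C(C)(C)[C@]14C[C@H](/C2=N\[N-]S(=O)(=O)c2ccc(C)cc2)[C@@H](C)[C@H]4OCc1ccccc1.[Li+] | intermediate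
28 | bridged C1 diazoalkane | O(Cc1ccccc1)C[C@]12C[C@@H]3OC(C)(C)O[C@@H]3C(C)(C)[C@]14C[C@H](C2=[N+]=[N-])[C@@H](C)[C@H]4OCc1ccccc1 | intermediate
29 | bridged C1 carbene | O(Cc1ccccc1)C[C@]12C[C@@H]3OC(C)(C)O[C@@H]3C(C)(C)[C@]14C[C@H]([C]2)[C@@H](C)[C@H]4OCc1ccccc1 | intermediate
30 | nortricyclane (cyclopropane C1–C2–C3; bridge C9; 4α- and 10-O-benzyl; 6α,7α-acetonide) | O(Cc1ccccc1)C[C@]12C[C@@H]3OC(C)(C)O[C@@H]3C(C)(C)[C@]14C[C@@H]5[C@H]2[C@]5(C)[C@H]4OCc1ccccc1 | intermediate
31 | 4α,10-diol of the cage acetonide | OC[C@]12C[C@@H]3OC(C)(C)O[C@@H]3C(C)(C)[C@]14C[C@@H]5[C@H]2[C@]5(C)[C@H]4O | intermediate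
32 | 4α,10-diacetate of the cage acetonide | CC(=O)OC[C@]12C[C@@H]3OC(C)(C)O[C@@H]3C(C)(C)[C@]14C[C@@H]5[C@H]2[C@]5(C)[C@H]4OC(C)=O | intermediate
33 | 6α,7α-diol 4α,10-diacetate | CC(=O)OC[C@]12C[C@H](O)[C@H](O)C(C)(C)[C@]13C[C@@H]1[C@H]2[C@]1(C)[C@H]3OC(C)=O | intermediate
34 | cyclic methyl orthoacetate of 33 (6α,7α-O-(1-methoxyethylidene)) | CC(=O)OC[C@]12C[C@@H]3OC(C)(OC)O[C@@H]3C(C)(C)[C@]14C[C@@H]5[C@H]2[C@]5(C)[C@H]4OC(C)=O | intermediate
35 | CNP0197219.1 (4α,7α,10-triacetate with free 6α-hydroxyl) | CC(=O)OC[C@]12C[C@H](OC(C)=O)[C@H](O)C(C)(C)[C@]13C[C@@H]1[C@H]2[C@]1(C)[C@H]3OC(C)=O | target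

**Step count and risks**

Total step count: 24. Longest linear sequence: 24 steps.

Step 20 is the most likely to fail. The dianion may be lost by Shapiro-type elimination or by proton transfer before the slow displacement at the neopentyl carbon, and the carbene may undergo a 1,2-alkyl shift instead of insertion. The fallback sets out from ketone 24 and runs the two ring closures separately by known chemistry. KHMDS in THF (−78 to 0 °C) forms the C2 potassium enolate, which closes the bridge by intramolecular ketone alkylation to bridged ketone F1. TsNHNH2 in EtOH then gives bridged tosylhydrazone F2. Its sodium salt (NaH) heated in diglyme at 150 °C undergoes the aprotic Bamford–Stevens 1,3-insertion and comes back to the route at 30.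

Step 12 is next. A [1,2]-shift or plain protonation of the α-alkoxymethyllithium may outrun the [2,3] shift onto the very hindered C4a terminus. The fallback sets out from tertiary alcohol 15 and uses a [3,3] shift on the same face. Johnson orthoester Claisen rearrangement (MeC(OEt)3, cat. EtCO2H, 140 °C) gives ethyl ester F3, and LiOH gives acid F4. Iododecarboxylation (PhI(OAc)2, I2, hν) gives homoallylic iodide F5. mCPBA on the convex α-face gives epoxy iodide F6. Borane opening as in step 14 comes back to the route at 21.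

Step 14 is third. Hydride may go to the wrong epoxide carbon, or the opening may lose its anti course through a free cation, giving the tertiary alcohol or the C3 epimer.

Further compounds
F1 | step 20 | bridged ketone (C9–C2 bond closed; C1 ketone; 4α- and 10-O-benzyl; acetonide) | O(Cc1ccccc1)C[C@]12C[C@@H]3OC(C)(C)O[C@@H]3C(C)(C)[C@]14C[C@H](C2=O)[C@@H](C)[C@H]4OCc1ccccc1
F2 | step 20 | (E)-N-tosylhydrazone of F1 | O(Cc1ccccc1)C[C@]12C[C@@H]3OC(C)(C)O[C@@H]3C(C)(C)[C@]14C[C@H](/C2=N\NS(=O)(=O)c2ccc(C)cc2)[C@@H](C)[C@H]4OCc1ccccc1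
F3 | step 12 | ethyl ester (4a-CH2CO2Et on the α-face; 3-methyl; C3=C4 alkene) | O(Cc1ccccc1)C[C@]12C[C@@H]3OC(C)(C)O[C@@H]3C(C)(C)[C@@]1(CC(=O)OCC)C=C(C)C[C@@H]2O[Si](C)(C)C(C)(C)C
F4 | step 12 | carboxylic acid from F3 | O(Cc1ccccc1)C[C@]12C[C@@H]3OC(C)(C)O[C@@H]3C(C)(C)[C@@]1(CC(=O)O)C=C(C)C[C@@H]2O[Si](C)(C)C(C)(C)C
F5 | step 12 | homoallylic iodide (4a-CH2I; C3=C4 alkene) | O(Cc1ccccc1)C[C@]12C[C@@H]3OC(C)(C)O[C@@H]3C(C)(C)[C@@]1(CI)C=C(C)C[C@@H]2O[Si](C)(C)C(C)(C)C
F6 | step 12 | 3α,4α-epoxide of F5 | O(Cc1ccccc1)C[C@]12C[C@@H]3OC(C)(C)O[C@@H]3C(C)(C)[C@@]1(CI)[C@@H]4O[C@]4(C)C[C@@H]2O[Si](C)(C)C(C)(C)C
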